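## Structural features

The target is a B-type procyanidin trimer digallate. It consists of three flavan (2-arylchroman) units, each with a phloroglucinol-type ring A, a catechol ring B and a pyran ring C; the upper and middle units are 2R with 2,3-cis geometry, the lower unit is 2R,3S (2,3-trans). The units are joined by two diarylmethine bonds, C4(upper)–C6(middle) and C4(middle)–C8(lower). Both C4 substituents are β, trans to the neighbouring O3, so each of the two upper rings C carries a contiguous C2/C3/C4 triad (2,3-cis-3,4-trans); there are eight stereocentres in all. O3 of the upper and middle units is galloylated while O3 of the lower unit is free, so three similar secondary alcohols must be told apart. Fragile groups are the eighteen free phenols (oxidation, base-induced C2 epimerisation), the two aryl esters (base) and both interflavan bonds, which ionise reversibly under acid. The real difficulty is the 4→6 link: C6 and C8 of a flavan ring A are nearly equivalent nucleophiles and C8 is the intrinsically preferred one, and the β configuration at both C4 centres must be set without oligomerisation. The feature exploited here is that C6 of the middle ring A is para to C8a–O1: a 4-substituted 3,5-dioxygenated phenol has two identical ortho carbons (the future C4a and C8), so closing ring C of the middle unit onto such a phenol can only give the 4→6 pattern.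

## Logic of the disconnections

23 ⇒ 22. The nineteen O–CH2Ph bonds are cut (eighteen phenolic, one on O3 of the lower unit). One neutral reductive step at the end then unveils every fragile phenol, and the benzyl group on the lower O3 marks the one secondary alcohol that stays free. The forward step must spare two aryl esters and two diarylmethine C–C bonds.

22 ⇒ 21 + 4. The ester C–O bond at O3 of the middle unit is cut. This oxygen is the oxirane oxygen until the key step, so the second gallate can only be added afterwards. The forward step is an acylation of a hindered, axial secondary alcohol that is the only free hydroxyl in 21.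

21 ⇒ 20 (key). The C4–C4a bond of the middle unit is cut, which opens ring C to a trans-oxirane tethered through O1–C2 to the central arene. The central ring of 20 carries the upper unit para to the ether oxygen, so its two ortho carbons are equivalent and the 4→6 question disappears. The cut removes one ring and the C4 stereocentre and turns a tris-flavan into two chiral-pool flavans joined by an acyclic three-carbon link. The forward step must close 6-endo with inversion at the benzylic oxirane carbon, without free-cation scrambling and without cleaving the existing diarylmethine bond.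

20 ⇒ 10 + 19. The aryl ether bond O1–C2 is cut. This divides the molecule into two halves of similar size, each built on one natural flavan. The forward step is an SN2 etherification with inversion at a benzylic carbinol carbon that leaves the adjacent oxirane intact.

19 ⇒ 18 ⇒ 17. The C2–H bond (carbinol from ketone) and the two C–O bonds of the oxirane (from the E-enone) are removed. The enone is a flat platform on which a reagent-controlled epoxidation sets C3 and C4 and a chelation-controlled reduction sets C2 relative to them. The forward steps need catalyst control of the enone face regardless of the remote stereocentres, and erythro selectivity in the reduction.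

17 ⇒ 15 + 16, then 15 ⇒ 13. The Cα=Cβ bond (future C3–C4 of the middle unit) is cut by an aldol condensation, and the C8–CHO bond by a formylation. The carbon that becomes C4 of the middle unit is thus placed on the lower flavan as a formyl group at its intrinsically most nucleophilic position, so the 4→8 link needs no union of two flavans. The forward steps need C8 over C6 selectivity (the natural preference) and E-selective condensation.

13 ⇒ 12 ⇒ 11. The O-benzyl bonds are cut, phenolic ones first and the one on O3 second. The two-stage protection avoids strong base while phenols are free.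

10 ⇒ 9 ⇒ 8 ⇒ 7. Two O-benzyl bonds and one O–Si bond on the central ring are adjusted so that only the oxygen para to the flavanyl group is free. The demand is site-selective silylation of the one unhindered hydroxyl among three.

7 ⇒ 5 + 6. The C4(upper)–aryl bond is cut. With 6 all three nucleophilic carbons are identical, so this diarylmethine bond forms with no regiochemical issue, and the 3-O-acyl group of 5 steers the arene to the β face. The forward step must stop at monoalkylation.

5 ⇒ 3 + 4, then 3 ⇒ 2 ⇒ 1. The ester C–O bond, the C4–O bond (benzylic oxidation) and four phenolic O-benzyl bonds are cut, leading back to the natural flavan.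

## Other disconnections considered

Alternative 1: The cut is at both diarylmethine bonds between intact flavans, which is the first plan that comes to mind. The forward key step would be a Lewis-acid Friedel–Crafts alkylation of the C4 cation from 5 with the C8-brominated nucleophile A1, giving the 4→6 dimer A2; the lower ring of A2 would then be oxidised at C4 and coupled with 12 in a second cationic step. The 4→6 regiochemistry rests only on a blocking atom. The second benzylic oxidation must distinguish the C4 methylene of the lower ring from the diarylmethine C4–H of the upper ring of A2. A C4 cation of a dimer can also fragment at the first, acid-labile interflavan bond, and each coupling needs an excess of nucleophile to hold back oligomers. The chosen plan makes one cationic bond only, to a symmetric partner.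

Alternative 2: The cut is at O1–C2 and C3–C4 of the middle ring C at once. The forward key step would be ortho-hydroxyalkylation of 10 with 15 to the benzhydrol A4, then dehydration in the presence of the (Z)-enol gallate A3, so that the resulting ortho-quinone methide undergoes an inverse-demand hetero-Diels–Alder reaction that leads directly to 22. This is shorter on paper. However, suprafacial addition of a Z-dienophile through the usual endo arrangement (aryl under the heterodiene) to an E-methide gives the all-cis triad with C2 and C4 aryl groups cis, whereas the target needs them trans (exo). Nothing controls the absolute face, and a stepwise path through a 3,4-dialkoxybenzyl cation would lose the Z geometry. In the chosen plan each of the three centres comes from a stereospecific event.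

Alternative 3: The cut is at C4–C4a and O1–C2 with ring C at the flav-2-ene oxidation level. The forward key step would be conjugate Friedel–Crafts addition of 10 to enone 17 and cyclodehydration to the 4H-chromene A5, followed by oxygenation of the enol ether C2=C3. C4 would be created by attack on a planar β-carbon with only remote stereocentres to bias it. Syn hydroboration anti to the C4 aryl group would give the 2,3-trans-3,4-trans triad, not the one required. The anti addition of H and O that is needed would pass through a 2-aryl oxocarbenium ion of unsecured facial preference. The chosen plan uses the same two fragments but oxidises the enone first (17 to 18), so that C3 and C4 derive from a trans-oxirane opened with inversion.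

Key step: step 15

Remark on the chemistry: the target is taken as read from its SMILES; rotamers about the two interflavan bonds are assumed to interconvert and are not treated as separate stereoisomers.

## Route

Step 1
Reactants: 1 (−)-epicatechin
Product: 2 5,7,3',4'-tetra-O-benzyl-(−)-epicatechin
Conditions: BnBr (4.4 equiv), K2CO3, DMF, 0 °C → rt
Reagents that add atoms: benzyl bromide, BrCc1ccccc1
Why: Williamson etherification; carbonate deprotonates only the four phenols, so the secondary 3-OH stays free, and the mild base should leave C2 untouched.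

Step 2
Reactants: 2 5,7,3',4'-tetra-O-benzyl-(−)-epicatechin
Product: 3 5,7,3',4'-tetra-O-benzyl-4β-(2-ethoxyethoxy)-(−)-epicatechin (4-alkoxy group trans to 3-OH)
Conditions: DDQ (2 equiv), 2-ethoxyethanol (5 equiv), CH2Cl2, rt
Reagents that add atoms: 2-ethoxyethanol, CCOCCO
Why: DDQ benzylic oxidation; hydride abstraction from C4 gives the cation stabilised by ring A, and the alcohol should capture it on the face anti to the pseudo-axial 3-OH, setting the 4β (3,4-trans) ether.

Step 3
Reactants: 3 5,7,3',4'-tetra-O-benzyl-4β-(2-ethoxyethoxy)-(−)-epicatechin; 4 3,4,5-tris(benzyloxy)benzoic acid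
Product: 5 5,7,3',4'-tetra-O-benzyl-4β-(2-ethoxyethoxy)-(−)-epicatechin 3-O-[3,4,5-tris(benzyloxy)benzoate]
Conditions: DCC, DMAP (cat.), CH2Cl2, rt
Reagents that add atoms: none
Why: Steglich esterification of the only free hydroxyl; the neutral conditions should keep the acid-labile C4 ether.

Step 4
Reactants: 5 the 4β-(2-ethoxyethoxy) gallate; 6 phloroglucinol
Product: 7 2-[5,7,3',4'-tetra-O-benzyl-3-O-(tri-O-benzylgalloyl)-(−)-epicatechin-4β-yl]benzene-1,3,5-triol
Conditions: 6 (8 equiv), BF3·OEt2 (0.5 equiv), THF/CH2Cl2, −40 → 0 °C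
Reagents that add atoms: none
Why: SN1 Friedel–Crafts alkylation; the Lewis acid ionises the C4 ether and the 3-O-acyl group screens the α face (acyloxonium participation), so the arene should enter β and give the 3,4-trans adduct. The three CH positions of 6 are identical, so no regiochemistry arises, and the excess suppresses dialkylation and self-condensation of 5.

Step 5
Reactants: 7 the flavan-4β-yl phloroglucinol
Product: 8 the mono-triisopropylsilyl ether of 7, silylated on the hydroxyl para to the flavanyl group
Conditions: iPr3SiCl (1.05 equiv), imidazole, DMF, −20 °C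
Reagents that add atoms: chlorotriisopropylsilane, CC(C)[Si](Cl)(C(C)C)C(C)C
Why: Phenol silylation; the hydroxyl para to the flavanyl group has two free ortho positions, whereas the other two each adjoin the bulky C4 substituent, so the hindered silyl chloride should select the para oxygen.

Step 6
Reactants: 8 the para-O-silyl diol
Product: 9 [3,5-bis(benzyloxy)-4-(flavan-4β-yl)phenyl] triisopropylsilyl ether (flavanyl = tetra-O-benzyl-3-O-(tri-O-benzylgalloyl)epicatechin-4-yl)
Conditions: BnBr, K2CO3, acetone, 50 °C
Reagents that add atoms: benzyl bromide, BrCc1ccccc1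
Why: Williamson etherification of the two remaining phenols; the aryl triisopropylsilyl ether and the gallate ester should tolerate anhydrous carbonate.

Step 7
Reactants: 9 the silyl ether
Product: 10 3,5-bis(benzyloxy)-4-[5,7,3',4'-tetra-O-benzyl-3-O-(tri-O-benzylgalloyl)-(−)-epicatechin-4β-yl]phenol
Conditions: Bu4NF, AcOH, THF, 0 °C
Reagents that add atoms: none
Why: Fluoride desilylation; buffering with acetic acid should protect the gallate ester from the basic fluoride.

Step 8
Reactants: 11 (+)-catechin
Product: 12 5,7,3',4'-tetra-O-benzyl-(+)-catechin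
Conditions: BnBr (4.4 equiv), K2CO3, DMF, 0 °C → rt
Reagents that add atoms: benzyl bromide, BrCc1ccccc1
Why: Williamson etherification of the four phenols, as in step 1.

Step 9
Reactants: 12 5,7,3',4'-tetra-O-benzyl-(+)-catechin
Product: 13 3,5,7,3',4'-penta-O-benzyl-(+)-catechin
Conditions: NaH, BnBr, DMF, 0 °C → rt
Reagents that add atoms: benzyl bromide, BrCc1ccccc1
Why: Williamson etherification of the secondary alkoxide; this benzyl group marks the one 3-OH that ends free, and with all phenols capped the strong base can no longer open ring C or epimerise C2.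

Step 10
Reactants: 13 3,5,7,3',4'-penta-O-benzyl-(+)-catechin
Product: 15 8-formyl-3,5,7,3',4'-penta-O-benzyl-(+)-catechin, via C8 dimethyliminium chloride 14 (not isolated)
Conditions: POCl3, DMF, 0 → 50 °C; then aq. NaOAc
Reagents that add atoms: N,N-dimethylformamide, CN(C)C=O; water, O
Why: Vilsmeier–Haack formylation; C8 is the usual site of electrophilic substitution in 5,7-di-O-alkyl flavans (para to O5, flanked by the less encumbering ring oxygen), and the iminium salt is hydrolysed on work-up.

Step 11
Reactants: 15 8-formyl-penta-O-benzylcatechin; 16 1-[3,4-bis(benzyloxy)phenyl]ethan-1-one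
Product: 17 (E)-1-[3,4-bis(benzyloxy)phenyl]-3-[3,5,7,3',4'-penta-O-benzyl-(+)-catechin-8-yl]prop-2-en-1-one
Conditions: KOH, EtOH/THF, rt
Reagents that add atoms: none
Why: Claisen–Schmidt condensation; the aldehyde cannot enolise and E1cB dehydration of the aldol should give the E-enone.

Step 12
Reactants: 17 the E-enone
Product: 18 (2R,3S)-trans-2,3-epoxy ketone of 17 (oxirane carbon next to C=O is R, aryl-bearing oxirane carbon is S)
Conditions: poly-L-leucine, urea·H2O2, DBU, THF, rt
Reagents that add atoms: hydrogen peroxide–urea, NC(N)=O.OO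
Why: Juliá–Colonna epoxidation (Weitz–Scheffer type); stepwise conjugate addition and closure give the trans-oxirane, and the poly-L-leucine helix should deliver hydroperoxide to the enone face that gives the (2R,3S) epoxide as with chalcone itself, the remote flavan stereocentres having little influence.

Step 13
Reactants: 18 the (2R,3S)-epoxy ketone
Product: 19 erythro epoxy alcohol, (S)-[3,4-bis(benzyloxy)phenyl][(2S,3S)-3-(penta-O-benzylcatechin-8-yl)oxiran-2-yl]methanol
Conditions: Zn(BH4)2, Et2O, −20 °C
Reagents that add atoms: none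
Why: Chelation-controlled reduction of an α,β-epoxy ketone; zinc bridges the carbonyl and oxirane oxygens and hydride should attack the carbonyl face not screened by the aryl-bearing oxirane carbon, giving the erythro (anti) alcohol.

Step 14
Reactants: 10 the central phenol carrying the upper unit; 19 the erythro epoxy alcohol
Product: 20 aryl ether of 10 with 19, carbinol carbon inverted to R, trans-oxirane unchanged
Conditions: PPh3, DIAD, toluene, 0 °C → rt
Reagents that add atoms: none
Why: Mitsunobu etherification; the unhindered phenol should displace the alkoxyphosphonium group by SN2 with inversion, turning the erythro alcohol into the threo ether that maps onto 2,3-cis, while the electron-withdrawing oxirane next to the reacting carbon disfavours ionisation.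

Step 15
Reactants: 20 the epoxy aryl ether
Product: 21 protected trimer, middle 3-OH free
Conditions: BF3·OEt2 (0.2 equiv), CH2Cl2 (0.005 M), −78 → −40 °C; Et3N quench
Reagents that add atoms: none
Why: BF3 coordinates the oxirane oxygen and polarises the benzylic C4–O bond, which the 2,4,6-trioxygenated ring A of the lower unit stabilises; an ortho carbon of the tethered central aryl ether attacks C4 from the side opposite the departing oxygen and rearomatisation leaves the 3-hydroxyl. The closest known reaction type is the intramolecular Friedel–Crafts epoxy–arene cyclisation of trans-3-arylglycidyl aryl ethers to trans-4-arylchroman-3-ols. Ring C of the middle unit closes in the 6-endo-tet mode (both oxirane carbons end in the ring); the 5-exo alternative at C3 is disfavoured because only C4 is benzylic. C4 is set by inversion at the trans-oxirane carbon, which places the lower unit β and trans to O3. C3 keeps the configuration written in by the epoxidation because its C–O bond is not broken, and C2 was fixed in step 14 and is not touched, so the 2,3-cis-3,4-trans triad follows from the threo-ether and trans-oxirane geometry of 20. Regioselectivity needs no control: the two carbons ortho to the ether oxygen are constitutionally equivalent because the upper unit sits para to that oxygen, so either closure gives the 4→6 pattern and a 4→8 isomer cannot arise. Chemoselectivity rests on the tethered trialkoxy ring being the most nucleophilic arene within reach; the catechol ring on C2 could only close a five-membered ring and the outer rings A can react only intermolecularly, which high dilution suppresses. Low temperature and sub-stoichiometric acid should spare both diarylmethine bonds and the ester.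

Step 16
Reactants: 21 the trimer with free middle 3-OH; 4 3,4,5-tris(benzyloxy)benzoic acid
Product: 22 nonadeca-O-benzyl derivative of the target (21 esterified at O3 of the middle unit with the tri-O-benzylgalloyl group)
Conditions: DCC, DMAP, CH2Cl2, rt → 35 °C
Reagents that add atoms: none
Why: Steglich esterification of the only free hydroxyl; the reaction type is established for axial 3-hydroxyls of 4-arylflavans.

Step 17
Reactants: 22 the perbenzylated digallate
Product: 23 CNP0112921.1
Conditions: H2 (1 atm), Pd(OH)2/C, THF/MeOH/H2O, rt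
Reagents that add atoms: none
Why: Hydrogenolysis of nineteen benzyl ethers under neutral conditions; the aryl esters and diarylmethine C–C bonds should survive and no stereocentre is touched.

## Compound list

1 | (−)-epicatechin | O[C@@H]1Cc2c(O)cc(O)cc2O[C@@H]1c1ccc(O)c(O)c1 | starting material
2 | 5,7,3',4'-tetra-O-benzyl-(−)-epicatechin | O[C@@H]1Cc2c(OCc5ccccc5)cc(OCc5ccccc5)cc2O[C@@H]1c1ccc(OCc5ccccc5)c(OCc5ccccc5)c1 | intermediate
3 | 5,7,3',4'-tetra-O-benzyl-4β-(2-ethoxyethoxy)-(−)-epicatechin | O[C@@H]1[C@@H](OCCOCC)c2c(OCc5ccccc5)cc(OCc5ccccc5)cc2O[C@@H]1c1ccc(OCc5ccccc5)c(OCc5ccccc5)c1 | intermediate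
4 | 3,4,5-tris(benzyloxy)benzoic acid | OC(=O)c1cc(OCc5ccccc5)c(OCc5ccccc5)c(OCc5ccccc5)c1 | starting material
5 | 5,7,3',4'-tetra-O-benzyl-4β-(2-ethoxyethoxy)-(−)-epicatechin 3-O-[3,4,5-tris(benzyloxy)benzoate] | O=C(O[C@@H]1[C@@H](OCCOCC)c2c(OCc5ccccc5)cc(OCc5ccccc5)cc2O[C@@H]1c1ccc(OCc5ccccc5)c(OCc5ccccc5)c1)c1cc(OCc5ccccc5)c(OCc5ccccc5)c(OCc5ccccc5)c1 | intermediate
6 | phloroglucinol | Oc1cc(O)cc(O)c1 | starting material
7 | 2-[5,7,3',4'-tetra-O-benzyl-3-O-(tri-O-benzylgalloyl)-(−)-epicatechin-4β-yl]benzene-1,3,5-triol | O=C(O[C@@H]1[C@@H](c2c(O)cc(O)cc2O)c2c(OCc5ccccc5)cc(OCc5ccccc5)cc2O[C@@H]1c1ccc(OCc5ccccc5)c(OCc5ccccc5)c1)c1cc(OCc5ccccc5)c(OCc5ccccc5)c(OCc5ccccc5)c1 | intermediate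
8 | mono-triisopropylsilyl ether of 7 at the hydroxyl para to the flavanyl group | O=C(O[C@@H]1[C@@H](c2c(O)cc(O[Si](C(C)C)(C(C)C)C(C)C)cc2O)c2c(OCc5ccccc5)cc(OCc5ccccc5)cc2O[C@@H]1c1ccc(OCc5ccccc5)c(OCc5ccccc5)c1)c1cc(OCc5ccccc5)c(OCc5ccccc5)c(OCc5ccccc5)c1 | intermediate
9 | [3,5-bis(benzyloxy)-4-(tetra-O-benzyl-3-O-(tri-O-benzylgalloyl)epicatechin-4β-yl)phenyl] triisopropylsilyl ether | O=C(O[C@@H]1[C@@H](c2c(OCc5ccccc5)cc(O[Si](C(C)C)(C(C)C)C(C)C)cc2OCc5ccccc5)c2c(OCc5ccccc5)cc(OCc5ccccc5)cc2O[C@@H]1c1ccc(OCc5ccccc5)c(OCc5ccccc5)c1)c1cc(OCc5ccccc5)c(OCc5ccccc5)c(OCc5ccccc5)c1 | intermediate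
10 | 3,5-bis(benzyloxy)-4-[5,7,3',4'-tetra-O-benzyl-3-O-(tri-O-benzylgalloyl)-(−)-epicatechin-4β-yl]phenol | O=C(O[C@@H]1[C@@H](c2c(OCc5ccccc5)cc(O)cc2OCc5ccccc5)c2c(OCc5ccccc5)cc(OCc5ccccc5)cc2O[C@@H]1c1ccc(OCc5ccccc5)c(OCc5ccccc5)c1)c1cc(OCc5ccccc5)c(OCc5ccccc5)c(OCc5ccccc5)c1 | intermediate
11 | (+)-catechin | O[C@H]1Cc2c(O)cc(O)cc2O[C@@H]1c1ccc(O)c(O)c1 | starting material
12 | 5,7,3',4'-tetra-O-benzyl-(+)-catechin | O[C@H]1Cc2c(OCc5ccccc5)cc(OCc5ccccc5)cc2O[C@@H]1c1ccc(OCc5ccccc5)c(OCc5ccccc5)c1 | intermediate
13 | 3,5,7,3',4'-penta-O-benzyl-(+)-catechin | O(Cc5ccccc5)[C@H]1Cc2c(OCc5ccccc5)cc(OCc5ccccc5)cc2O[C@@H]1c1ccc(OCc5ccccc5)c(OCc5ccccc5)c1 | intermediate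
14 | C8 N,N-dimethyliminium chloride of 13 (not isolated) | C[N+](C)=Cc1c(OCc5ccccc5)cc(OCc5ccccc5)c2c1O[C@H](c3ccc(OCc5ccccc5)c(OCc5ccccc5)c3)[C@@H](OCc5ccccc5)C2.[Cl-] | intermediate
15 | 8-formyl-3,5,7,3',4'-penta-O-benzyl-(+)-catechin | O=Cc1c(OCc5ccccc5)cc(OCc5ccccc5)c2c1O[C@H](c3ccc(OCc5ccccc5)c(OCc5ccccc5)c3)[C@@H](OCc5ccccc5)C2 | intermediate
16 | 1-[3,4-bis(benzyloxy)phenyl]ethan-1-one | CC(=O)c1ccc(OCc5ccccc5)c(OCc5ccccc5)c1 | starting material
17 | (E)-1-[3,4-bis(benzyloxy)phenyl]-3-[penta-O-benzyl-(+)-catechin-8-yl]prop-2-en-1-one | O=C(/C=C/c1c(OCc5ccccc5)cc(OCc5ccccc5)c2c1O[C@H](c3ccc(OCc5ccccc5)c(OCc5ccccc5)c3)[C@@H](OCc5ccccc5)C2)c1ccc(OCc5ccccc5)c(OCc5ccccc5)c1 | intermediate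
18 | (2R,3S)-trans-2,3-epoxy ketone of 17 | O=C([C@@H]6O[C@H]6c1c(OCc5ccccc5)cc(OCc5ccccc5)c2c1O[C@H](c3ccc(OCc5ccccc5)c(OCc5ccccc5)c3)[C@@H](OCc5ccccc5)C2)c1ccc(OCc5ccccc5)c(OCc5ccccc5)c1 | intermediate
19 | (S)-[3,4-bis(benzyloxy)phenyl][(2S,3S)-3-(penta-O-benzylcatechin-8-yl)oxiran-2-yl]methanol (erythro) | O[C@@H](c1ccc(OCc5ccccc5)c(OCc5ccccc5)c1)[C@@H]6O[C@H]6c1c(OCc5ccccc5)cc(OCc5ccccc5)c2c1O[C@H](c3ccc(OCc5ccccc5)c(OCc5ccccc5)c3)[C@@H](OCc5ccccc5)C2 | intermediate
20 | aryl ether of phenol 10 with 19 (carbinol carbon inverted to R, trans-oxirane retained) | O=C(O[C@@H]1[C@@H](c2c(OCc5ccccc5)cc(O[C@H](c3ccc(OCc5ccccc5)c(OCc5ccccc5)c3)[C@@H]6O[C@H]6c7c(OCc5ccccc5)cc(OCc5ccccc5)c8c7O[C@H](c9ccc(OCc5ccccc5)c(OCc5ccccc5)c9)[C@@H](OCc5ccccc5)C8)cc2OCc5ccccc5)c2c(OCc5ccccc5)cc(OCc5ccccc5)cc2O[C@@H]1c1ccc(OCc5ccccc5)c(OCc5ccccc5)c1)c1cc(OCc5ccccc5)c(OCc5ccccc5)c(OCc5ccccc5)c1 | intermediate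
21 | protected trimer, middle 3-OH free | O=C(O[C@@H]1[C@@H](c2c(OCc5ccccc5)cc3c(c2OCc5ccccc5)[C@H](c2c(OCc5ccccc5)cc(OCc5ccccc5)c4c2O[C@H](c2ccc(OCc5ccccc5)c(OCc5ccccc5)c2)[C@@H](OCc5ccccc5)C4)[C@@H](O)[C@@H](c2ccc(OCc5ccccc5)c(OCc5ccccc5)c2)O3)c2c(OCc5ccccc5)cc(OCc5ccccc5)cc2O[C@@H]1c1ccc(OCc5ccccc5)c(OCc5ccccc5)c1)c1cc(OCc5ccccc5)c(OCc5ccccc5)c(OCc5ccccc5)c1 | intermediate
22 | nonadeca-O-benzyl derivative of the target (middle O3 esterified with the tri-O-benzylgalloyl group) | O=C(O[C@@H]1[C@@H](c2c(OCc5ccccc5)cc3c(c2OCc5ccccc5)[C@H](c2c(OCc5ccccc5)cc(OCc5ccccc5)c4c2O[C@H](c2ccc(OCc5ccccc5)c(OCc5ccccc5)c2)[C@@H](OCc5ccccc5)C4)[C@@H](OC(=O)c2cc(OCc5ccccc5)c(OCc5ccccc5)c(OCc5ccccc5)c2)[C@@H](c2ccc(OCc5ccccc5)c(OCc5ccccc5)c2)O3)c2c(OCc5ccccc5)cc(OCc5ccccc5)cc2O[C@@H]1c1ccc(OCc5ccccc5)c(OCc5ccccc5)c1)c1cc(OCc5ccccc5)c(OCc5ccccc5)c(OCc5ccccc5)c1 | intermediate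
23 | CNP0112921.1 | O=C(O[C@@H]1[C@@H](c2c(O)cc3c(c2O)[C@H](c2c(O)cc(O)c4c2O[C@H](c2ccc(O)c(O)c2)[C@@H](O)C4)[C@@H](OC(=O)c2cc(O)c(O)c(O)c2)[C@@H](c2ccc(O)c(O)c2)O3)c2c(O)cc(O)cc2O[C@@H]1c1ccc(O)c(O)c1)c1cc(O)c(O)c(O)c1 | target

## Step count and least certain steps

Total: 17 steps. Longest linear sequence: 11 steps (steps 1 to 7, then 14 to 17); the lower branch (steps 8 to 13) joins at step 14.

Step 15 (key step). The most likely failure is ionisation of the oxirane to a free benzylic cation before the ring closes, with loss of the anti course at C4 or a 1,2-hydride shift to a ketone (Meinwald rearrangement). The cause is the very electron-rich aryl group on the oxirane. Fallback: the order of the two ring bonds is reversed, setting out from 10 and 18 and returning at 21. Phenol 10 would be alkylated at its ortho carbon by the epoxy ketone 18 in hexafluoroisopropanol/CH2Cl2 (intermolecular Friedel–Crafts opening at the benzylic carbon with inversion; a protic activator is used because a Lewis acid would invite the 1,2-acyl shift of the epoxy ketone). The resulting hydroxy ketone closes onto the phenol to the cyclic hemiketal F1, and ionic hydrogenation (Et3SiH, BF3·OEt2, CH2Cl2, −78 °C), by axial hydride delivery trans to the pseudo-axial 3-hydroxyl, would give 21. The carbonyl group next to the oxirane tempers ionisation at the stage where C4 is set.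

Step 14. The likely failure is ionisation of the activated benzylic alcohol (SN1) with erosion of the inversion, or sluggish substitution at the crowded carbinol carbon. Fallback: the ether bond is made before the oxirane exists, setting out from 17 and 10 and returning at 20. Corey–Bakshi–Shibata reduction of 17 (Me-CBS oxazaborolidine, BH3·SMe2) would give the (S,E)-allylic alcohol F2, and ClCO2Me/pyridine its methyl carbonate F3. Tsuji–Trost etherification of F3 with 10 (Pd(PPh3)4, THF) should proceed with net retention at the allyl terminus remote from the di-ortho-substituted aryl group, giving the allyl aryl ether F4. Shi epoxidation of F4 (fructose-derived ketone of the matching series, KHSO5, K2CO3 buffer) would then give 20.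

Step 12. The likely failure is slow or poorly face-selective addition of hydroperoxide to an enone whose β-aryl group is di-ortho-substituted and electron-rich. Fallback: the oxirane is built from the aldehyde, setting out from 15 and returning at 18. An asymmetric Darzens condensation of 15 with 2-bromo-1-[3,4-bis(benzyloxy)phenyl]ethan-1-one (cinchona-derived quaternary ammonium phase-transfer catalyst, LiOH, Bu2O) would give the trans-epoxy ketone 18 directly; this fallback makes no new isolated compound (F0).

Step 5. The likely failure is insufficient site selectivity in silylating one of three phenols. Fallback: the oxygen pattern is built into the nucleophile, setting out from 5 and returning at 9. Commercial 3,5-bis(benzyloxy)phenol would be silylated (iPr3SiCl, imidazole) to 1,3-bis(benzyloxy)-5-(triisopropylsilyloxy)benzene F5. Friedel–Crafts alkylation of F5 with 5 (BF3·OEt2, CH2Cl2, −40 °C) should occur between the two benzyloxy groups, the two other positions being screened by the bulky silyl ether, and would give 9 without passing through 7 and 8.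

## Further compounds

F1 | step 15 | cyclic hemiketal (2-hydroxy derivative of 21; C2 as an equilibrating mixture) | O=C(O[C@@H]1[C@@H](c2c(OCc5ccccc5)cc3c(c2OCc5ccccc5)[C@H](c2c(OCc5ccccc5)cc(OCc5ccccc5)c4c2O[C@H](c2ccc(OCc5ccccc5)c(OCc5ccccc5)c2)[C@@H](OCc5ccccc5)C4)[C@@H](O)C(O)(c2ccc(OCc5ccccc5)c(OCc5ccccc5)c2)O3)c2c(OCc5ccccc5)cc(OCc5ccccc5)cc2O[C@@H]1c1ccc(OCc5ccccc5)c(OCc5ccccc5)c1)c1cc(OCc5ccccc5)c(OCc5ccccc5)c(OCc5ccccc5)c1
F2 | step 14 | (S,E)-1-[3,4-bis(benzyloxy)phenyl]-3-(penta-O-benzylcatechin-8-yl)prop-2-en-1-ol | O[C@H](c1ccc(OCc5ccccc5)c(OCc5ccccc5)c1)/C=C/c1c(OCc5ccccc5)cc(OCc5ccccc5)c2c1O[C@H](c3ccc(OCc5ccccc5)c(OCc5ccccc5)c3)[C@@H](OCc5ccccc5)C2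
F3 | step 14 | methyl carbonate of F2 | COC(=O)O[C@H](c1ccc(OCc5ccccc5)c(OCc5ccccc5)c1)/C=C/c1c(OCc5ccccc5)cc(OCc5ccccc5)c2c1O[C@H](c3ccc(OCc5ccccc5)c(OCc5ccccc5)c3)[C@@H](OCc5ccccc5)C2
F4 | step 14 | (E)-allyl aryl ether of 10 (20 with an alkene in place of the oxirane) | O=C(O[C@@H]1[C@@H](c2c(OCc5ccccc5)cc(O[C@H](c3ccc(OCc5ccccc5)c(OCc5ccccc5)c3)/C=C/c7c(OCc5ccccc5)cc(OCc5ccccc5)c8c7O[C@H](c9ccc(OCc5ccccc5)c(OCc5ccccc5)c9)[C@@H](OCc5ccccc5)C8)cc2OCc5ccccc5)c2c(OCc5ccccc5)cc(OCc5ccccc5)cc2O[C@@H]1c1ccc(OCc5ccccc5)c(OCc5ccccc5)c1)c1cc(OCc5ccccc5)c(OCc5ccccc5)c(OCc5ccccc5)c1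
F5 | step 5 | 1,3-bis(benzyloxy)-5-(triisopropylsilyloxy)benzene | CC(C)[Si](Oc1cc(OCc5ccccc5)cc(OCc5ccccc5)c1)(C(C)C)C(C)C
F0 | step 12 | none | none
A1 | alternative 1 | 8-bromo-5,7,3',4'-tetra-O-benzyl-(−)-epicatechin | O[C@@H]1Cc2c(OCc5ccccc5)cc(OCc5ccccc5)c(Br)c2O[C@@H]1c1ccc(OCc5ccccc5)c(OCc5ccccc5)c1
A2 | alternative 1 | [tetra-O-benzyl-3-O-(tri-O-benzylgalloyl)epicatechin]-(4β→6)-[8-bromo-tetra-O-benzylepicatechin] | O=C(O[C@@H]1[C@@H](c2c(OCc5ccccc5)c(Br)c3c(c2OCc5ccccc5)C[C@@H](O)[C@@H](c2ccc(OCc5ccccc5)c(OCc5ccccc5)c2)O3)c2c(OCc5ccccc5)cc(OCc5ccccc5)cc2O[C@@H]1c1ccc(OCc5ccccc5)c(OCc5ccccc5)c1)c1cc(OCc5ccccc5)c(OCc5ccccc5)c(OCc5ccccc5)c1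
A3 | alternative 2 | (Z)-2-[3,4-bis(benzyloxy)phenyl]ethenyl 3,4,5-tris(benzyloxy)benzoate | O=C(O/C=C\c1ccc(OCc5ccccc5)c(OCc5ccccc5)c1)c1cc(OCc5ccccc5)c(OCc5ccccc5)c(OCc5ccccc5)c1
A4 | alternative 2 | ortho-hydroxybenzhydrol from 10 and 15 (carbinol centre either way) | O=C(O[C@@H]1[C@@H](c2c(OCc5ccccc5)cc(O)c(C(O)c7c(OCc5ccccc5)cc(OCc5ccccc5)c8c7O[C@H](c9ccc(OCc5ccccc5)c(OCc5ccccc5)c9)[C@@H](OCc5ccccc5)C8)c2OCc5ccccc5)c2c(OCc5ccccc5)cc(OCc5ccccc5)cc2O[C@@H]1c1ccc(OCc5ccccc5)c(OCc5ccccc5)c1)c1cc(OCc5ccccc5)c(OCc5ccccc5)c(OCc5ccccc5)c1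
A5 | alternative 3 | 4H-chromene (flav-2-ene) from 10 and 17, C4 drawn in the required configuration | O=C(O[C@@H]1[C@@H](c2c(OCc5ccccc5)cc3c(c2OCc5ccccc5)[C@H](c2c(OCc5ccccc5)cc(OCc5ccccc5)c4c2O[C@H](c2ccc(OCc5ccccc5)c(OCc5ccccc5)c2)[C@@H](OCc5ccccc5)C4)C=C(c2ccc(OCc5ccccc5)c(OCc5ccccc5)c2)O3)c2c(OCc5ccccc5)cc(OCc5ccccc5)cc2O[C@@H]1c1ccc(OCc5ccccc5)c(OCc5ccccc5)c1)c1cc(OCc5ccccc5)c(OCc5ccccc5)c(OCc5ccccc5)c1
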